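**Retrosynthetic overview**
1. Target 27 ⇐ C14 acetylation ⇐ tartrate-controlled Sharpless epoxidation of allylic alcohol 25 (oxirane, last ring) ⇐ C8 methacrylation and α-methylenation of macrocyclic lactone 18.
2. Ten-membered ring (second ring) ⇐ new nickel-catalysed intramolecular reductive alkyne–epoxide coupling of 17 (C9–C10 bond; fixes the 1(10) olefin geometry).
3. Epoxide 17 ⇐ CBS reduction and ring closure of bromomethyl ketone 15 (sets C8) ⇐ diazoketone homologation of acid 12.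
4. γ-Lactone (first ring; sets C6 and C7) ⇐ Evans syn-aldol/lactonisation of succinyl imide 9 with enynal 6.
5. Enynal 6 ⇐ Negishi carboalumination/hydroxymethylation of diyne silyl ether 3 ⇐ hexa-1,5-diyne 1.

Assumptions: commercial reagents are not numbered; ten-membered-ring compounds carry germacrane numbering (ring C1–C10, lactone carbons C11–C13 on C7, C14 on C10, C15 on C4), also used to label atoms of acyclic precursors; TBDPS = tert-butyldiphenylsilyl, TES = triethylsilyl.

Step 1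
Reactants: 1 hexa-1,5-diyne
Product: 2 hepta-2,6-diyn-1-ol
Conditions: 1 (3 equiv), EtMgBr (1 equiv), THF, 0 to 40 °C; (CH2O)n, 45 °C; H2O quench
Reagents that add atoms: paraformaldehyde (formaldehyde unit), C=O
Why: Acetylide hydroxymethylation (alkynyl Grignard addition to formaldehyde) of the mono-metalated diyne installs C14 with its oxygen and keeps the second terminal alkyne for step 3, with no stereocentre formed.

Step 2
Reactants: 2 hepta-2,6-diyn-1-ol
Product: 3 tert-butyl(hepta-2,6-diyn-1-yloxy)diphenylsilane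
Conditions: TBDPSCl, imidazole, CH2Cl2, 0 °C to rt
Reagents that add atoms: tert-butyl(chloro)diphenylsilane, CC(C)(C)[Si](Cl)(c1ccccc1)c1ccccc1
Why: Imidazole-promoted silylation gives a bulky, robust C14–O protecting group that survives every step up to step 16.

Step 3
Reactants: 3 tert-butyl(hepta-2,6-diyn-1-yloxy)diphenylsilane
Product: 5 (2E)-3-methyl-8-[(TBDPS)oxy]oct-2-en-6-yn-1-ol, via alkenylalane 4 (not isolated)
Conditions: Me3Al (2.5 equiv), Cp2ZrCl2 (25 mol %), CH2Cl2, rt; then THF, n-BuLi, −78 °C; (CH2O)n, rt; H2O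
Reagents that add atoms: trimethylaluminium, C[Al](C)C; paraformaldehyde (formaldehyde unit), C=O
Why: Zirconium-catalysed Negishi carboalumination adds Me and Al syn across the terminal alkyne only (the internal alkyne is far slower) and the derived alanate is trapped by formaldehyde with retention, fixing the (E)-C4=C5 olefin.

Step 4
Reactants: 5 (2E)-3-methyl-8-[(TBDPS)oxy]oct-2-en-6-yn-1-ol
Product: 6 (2E)-3-methyl-8-[(TBDPS)oxy]oct-2-en-6-ynal
Conditions: MnO2 (20 equiv), CH2Cl2, rt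
Reagents that add atoms: none
Why: Chemoselective allylic alcohol oxidation with MnO2 gives the (E)-enal without touching the alkyne or silyl ether and without olefin isomerisation.

Step 5
Reactants: 7 (4S)-4-benzyl-1,3-oxazolidin-2-one; 8 methyl 4-chloro-4-oxobutanoate
Product: 9 methyl 4-[(4S)-4-benzyl-2-oxo-1,3-oxazolidin-3-yl]-4-oxobutanoate
Conditions: n-BuLi, THF, −78 °C; then 8, −78 to 0 °C
Reagents that add atoms: none
Why: N-acylation of the lithiated Evans oxazolidinone by the acid chloride is faster than attack on the methyl ester and gives the succinate imide that supplies C7, C8, C11 and C12.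

Step 6
Reactants: 9 methyl 4-[(4S)-4-benzyl-2-oxo-1,3-oxazolidin-3-yl]-4-oxobutanoate; 6 (2E)-3-methyl-8-[(TBDPS)oxy]oct-2-en-6-ynal
Product: 11 (4S)-4-benzyl-3-({(2R,3S)-2-[(1E)-2-methyl-7-[(TBDPS)oxy]hept-1-en-5-yn-1-yl]-5-oxooxolan-3-yl}carbonyl)-1,3-oxazolidin-2-one, via aldol adduct 10 (not isolated)
Conditions: Bu2BOTf, iPr2NEt, CH2Cl2, −78 to 0 °C; 6, −78 to 0 °C; H2O2, pH 7 buffer, MeOH, 0 °C; then PPTS (cat.), CH2Cl2, rt
Reagents that add atoms: none
Why: Evans syn-aldol reaction in which the (Z)-boron enolate adds to the enal through a Zimmerman–Traxler chair on the face left open by the (S)-benzyl auxiliary, setting C7 and C6 (adduct (3S,4R)), after which the C6 hydroxyl lactonises onto the methyl ester to give the trans-4,5-disubstituted γ-lactone.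

Step 7
Reactants: 11 lactone imide
Product: 12 (2R,3S)-2-[(1E)-2-methyl-7-[(TBDPS)oxy]hept-1-en-5-yn-1-yl]-5-oxooxolane-3-carboxylic acid
Conditions: LiOH, H2O2, THF/H2O, 0 °C; Na2SO3; HCl to pH 2
Reagents that add atoms: hydrogen peroxide, OO
Why: Hydroperoxide-mediated Evans auxiliary cleavage attacks the exocyclic imide carbonyl selectively and any lactone opened by hydroxide re-closes on acidification, so C6 and C7 are unchanged.

Step 8
Reactants: 12 lactone acid
Product: 15 (4S,5R)-4-(bromoacetyl)-5-[(1E)-2-methyl-7-[(TBDPS)oxy]hept-1-en-5-yn-1-yl]oxolan-2-one, via acid chloride 13 (not isolated), via diazoketone 14 (not isolated)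
Conditions: (COCl)2, DMF (cat.), CH2Cl2, 0 °C to rt; CH2N2, Et2O, 0 °C; HBr (48% aq), −20 °C
Reagents that add atoms: diazomethane, C=[N+]=[N-]; hydrogen bromide, Br
Why: Acid chloride formation, acylation of diazomethane and hydrobromination of the diazoketone (first stage of an Arndt–Eistert sequence) add C9 as CH2Br under non-basic conditions that neither epimerise C7 nor trigger β-elimination of the lactone oxygen.

Step 9
Reactants: 15 bromomethyl ketone
Product: 16 (4R,5R)-4-[(1S)-2-bromo-1-hydroxyethyl]-5-[(1E)-2-methyl-7-[(TBDPS)oxy]hept-1-en-5-yn-1-yl]oxolan-2-one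
Conditions: (S)-Me-CBS oxazaborolidine (20 mol %), catecholborane, toluene, −78 °C
Reagents that add atoms: none
Why: Corey–Bakshi–Shibata reduction in which the (S)-oxazaborolidine treats the branched C7 substituent as the large and CH2Br as the small group and delivers hydride to give the (8S)-bromohydrin under reagent control, while alkyne and olefin are not hydroborated by catecholborane at −78 °C.

Step 10
Reactants: 16 bromohydrin
Product: 17 (4S,5R)-5-[(1E)-2-methyl-7-[(TBDPS)oxy]hept-1-en-5-yn-1-yl]-4-[(2S)-oxiran-2-yl]oxolan-2-one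
Conditions: K2CO3, MeCN, 0 °C to rt
Reagents that add atoms: none
Why: Intramolecular Williamson etherification (3-exo-tet closure of the bromohydrin) gives the terminal epoxide with C8 untouched, and the mild carbonate base does not enolise the lactone.

Step 11
Reactants: 17 epoxy alkynyl lactone
Product: 18 (6R,7R,8R)-8-hydroxy-14-[(TBDPS)oxy]germacra-1(10)Z,4E-dien-12,6-olide
Conditions: Ni(cod)2 (20 mol %), P(c-C5H9)3 (40 mol %), Et3B (3 equiv), THF, 35 °C, slow addition of 17 to 0.002 M; aqueous work-up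
Reagents that add atoms: none
Why: Proposed new method: zerovalent nickel bearing a bulky electron-rich phosphine should oxidatively add to the less hindered C9–O bond of the Et3B-activated epoxide, insert the tethered alkyne in a syn manner so that C9 bonds to C10 and nickel to C1, and then, after ethyl transfer from boron, β-hydride elimination and C–H reductive elimination, place H on C1 cis to C9, which closes the ten-membered ring, fixes the 1(10) olefin with C2 and C9 trans and leaves C8 untouched; endo closure is favoured because the exo mode would give an (E)-cyclononene and because the bulky ligand prefers the small CH2 tether rather than CH2OTBDPS next to nickel; the closest known reaction type is the nickel-catalysed reductive coupling of alkynes with epoxides, known between two molecules and for five- and six-membered rings, together with nickel-catalysed reductive alkyne–aldehyde macrocyclisation.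

Step 12
Reactants: 18 macrocyclic hydroxy lactone
Product: 19 (6R,7S,8R)-8-[(TES)oxy]-14-[(TBDPS)oxy]germacra-1(10)Z,4E-dien-12,6-olide
Conditions: TESOTf, 2,6-lutidine, CH2Cl2, −78 °C
Reagents that add atoms: triethylsilyl trifluoromethanesulfonate, CC[Si](CC)(CC)OS(=O)(=O)C(F)(F)F
Why: Silylation with the silyl triflate protects the hindered C8 hydroxyl so that its alkoxide cannot translactonise to the 12,8-olide during the enolate chemistry of step 13.

Step 13
Reactants: 19 silyl-protected macrocyclic lactone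
Product: 22 (6R,7S,8R)-8-[(TES)oxy]-14-[(TBDPS)oxy]germacra-1(10)Z,4E,11(13)-trien-12,6-olide, via Mannich base 20 (not isolated), via ammonium iodide 21 (not isolated)
Conditions: LiN(iPr)2, THF, −78 °C; Me2N=CH2 iodide, −78 °C to rt; MeI, MeOH, rt; NaHCO3, CH2Cl2/H2O, rt
Reagents that add atoms: N,N-dimethylmethyleneiminium iodide (Eschenmoser's salt), C=[N+](C)C.[I-]
Why: Eschenmoser methylenation (Mannich reaction of the lithium lactone enolate, N-methylation and Hofmann-type β-elimination) installs the exocyclic C11=C13 olefin and destroys the temporary C11 stereocentre.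

Step 14
Reactants: 22 α-methylene lactone bis-silyl ether
Product: 23 (6R,7R,8R)-8-hydroxy-14-[(TBDPS)oxy]germacra-1(10)Z,4E,11(13)-trien-12,6-olide
Conditions: HF·pyridine, pyridine, THF, 0 °C
Reagents that add atoms: none
Why: Buffered fluoride desilylation cleaves the secondary triethylsilyl ether much faster than the tert-butyldiphenylsilyl ether and avoids protic acid that could trigger transannular cyclisation of the 1(10),4-diene.

Step 15
Reactants: 23 C8 alcohol
Product: 24 (6R,7R,8R)-8-(methacryloyloxy)-14-[(TBDPS)oxy]germacra-1(10)Z,4E,11(13)-trien-12,6-olide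
Conditions: methacrylic anhydride, Et3N, DMAP (cat.), CH2Cl2, 0 °C to rt
Reagents that add atoms: methacrylic anhydride, CC(=C)C(=O)OC(=O)C(C)=C
Why: DMAP-catalysed acylation (Steglich-type) of the C8 alcohol installs the methacrylate with retention at C8.

Step 16
Reactants: 24 C8 methacrylate silyl ether
Product: 25 (6R,7R,8R)-14-hydroxy-8-(methacryloyloxy)germacra-1(10)Z,4E,11(13)-trien-12,6-olide
Conditions: HF·pyridine, THF, 0 °C to rt
Reagents that add atoms: none
Why: Fluoride-mediated desilylation frees the primary allylic C14 alcohol needed to direct the epoxidation, while both acrylate units and the allylic lactone are inert to HF·pyridine.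

Step 17
Reactants: 25 allylic alcohol
Product: 26 (1R,6R,7R,8R,10S)-1,10-epoxy-14-hydroxy-8-(methacryloyloxy)germacra-4E,11(13)-dien-12,6-olide
Conditions: Ti(OiPr)4 (20 mol %), L-(+)-diethyl tartrate (24 mol %), t-BuOOH, 4 Å molecular sieves, CH2Cl2, −20 °C
Reagents that add atoms: tert-butyl hydroperoxide, CC(C)(C)OO
Why: Katsuki–Sharpless asymmetric epoxidation in which the titanium tartrate binds the C14 allylic alcohol and L-(+)-diethyl tartrate delivers oxygen to the face that gives (1R,10S), the syn-stereospecific addition keeping C2 and C9 trans on the oxirane while the electron-poor acrylates and the unbound C4=C5 olefin are not epoxidised.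

Step 18
Reactants: 26 epoxy alcohol
Product: 27 (1R,6R,7R,8R,10S)-14-acetoxy-1,10-epoxy-8-(methacryloyloxy)germacra-4E,11(13)-dien-12,6-olide (CNP0150481.3)
Conditions: Ac2O, pyridine, DMAP (cat.), CH2Cl2, 0 °C
Reagents that add atoms: acetic anhydride, CC(=O)OC(C)=O
Why: Acetylation of the primary C14 alcohol under mild nucleophilic catalysis, with no acid that could open the epoxide, completes the target.

**Compound list**
1 | hexa-1,5-diyne | C#CCCC#C | starting material
2 | hepta-2,6-diyn-1-ol | OCC#CCCC#C | intermediate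
3 | tert-butyl(hepta-2,6-diyn-1-yloxy)diphenylsilane | C#CCCC#CCO[Si](C(C)(C)C)(c1ccccc1)c1ccccc1 | intermediate
4 | dimethyl{(1E)-2-methyl-7-[(TBDPS)oxy]hept-1-en-5-yn-1-yl}alumane (alkenylalane) | C[Al](C)/C=C(C)/CCC#CCO[Si](C(C)(C)C)(c1ccccc1)c1ccccc1 | intermediate
5 | (2E)-3-methyl-8-[(TBDPS)oxy]oct-2-en-6-yn-1-ol | OC/C=C(C)/CCC#CCO[Si](C(C)(C)C)(c1ccccc1)c1ccccc1 | intermediate
6 | (2E)-3-methyl-8-[(TBDPS)oxy]oct-2-en-6-ynal | O=C/C=C(C)/CCC#CCO[Si](C(C)(C)C)(c1ccccc1)c1ccccc1 | intermediate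
7 | (4S)-4-benzyl-1,3-oxazolidin-2-one | O=C1N[C@@H](Cc2ccccc2)CO1 | starting material
8 | methyl 4-chloro-4-oxobutanoate | COC(=O)CCC(Cl)=O | starting material
9 | methyl 4-[(4S)-4-benzyl-2-oxo-1,3-oxazolidin-3-yl]-4-oxobutanoate | COC(=O)CCC(=O)N1[C@@H](Cc2ccccc2)COC1=O | intermediate
10 | methyl (3S,4R,5E)-3-{[(4S)-4-benzyl-2-oxo-1,3-oxazolidin-3-yl]carbonyl}-4-hydroxy-6-methyl-11-[(TBDPS)oxy]undec-5-en-9-ynoate (aldol adduct) | COC(=O)C[C@H](C(=O)N1[C@@H](Cc2ccccc2)COC1=O)[C@H](O)/C=C(C)/CCC#CCO[Si](C(C)(C)C)(c1ccccc1)c1ccccc1 | intermediate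
11 | (4S)-4-benzyl-3-({(2R,3S)-2-[(1E)-2-methyl-7-[(TBDPS)oxy]hept-1-en-5-yn-1-yl]-5-oxooxolan-3-yl}carbonyl)-1,3-oxazolidin-2-one | O=C1C[C@H](C(=O)N2[C@@H](Cc3ccccc3)COC2=O)[C@@H](/C=C(C)/CCC#CCO[Si](C(C)(C)C)(c2ccccc2)c2ccccc2)O1 | intermediate
12 | (2R,3S)-2-[(1E)-2-methyl-7-[(TBDPS)oxy]hept-1-en-5-yn-1-yl]-5-oxooxolane-3-carboxylic acid | O=C1C[C@H](C(=O)O)[C@@H](/C=C(C)/CCC#CCO[Si](C(C)(C)C)(c2ccccc2)c2ccccc2)O1 | intermediate
13 | (2R,3S)-2-[(1E)-2-methyl-7-[(TBDPS)oxy]hept-1-en-5-yn-1-yl]-5-oxooxolane-3-carbonyl chloride (acid chloride) | O=C1C[C@H](C(Cl)=O)[C@@H](/C=C(C)/CCC#CCO[Si](C(C)(C)C)(c2ccccc2)c2ccccc2)O1 | intermediate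
14 | (4S,5R)-4-(diazoacetyl)-5-[(1E)-2-methyl-7-[(TBDPS)oxy]hept-1-en-5-yn-1-yl]oxolan-2-one (diazoketone) | O=C1C[C@H](C(=O)C=[N+]=[N-])[C@@H](/C=C(C)/CCC#CCO[Si](C(C)(C)C)(c2ccccc2)c2ccccc2)O1 | intermediate
15 | (4S,5R)-4-(bromoacetyl)-5-[(1E)-2-methyl-7-[(TBDPS)oxy]hept-1-en-5-yn-1-yl]oxolan-2-one | O=C1C[C@H](C(=O)CBr)[C@@H](/C=C(C)/CCC#CCO[Si](C(C)(C)C)(c2ccccc2)c2ccccc2)O1 | intermediate
16 | (4R,5R)-4-[(1S)-2-bromo-1-hydroxyethyl]-5-[(1E)-2-methyl-7-[(TBDPS)oxy]hept-1-en-5-yn-1-yl]oxolan-2-one | O=C1C[C@H]([C@H](O)CBr)[C@@H](/C=C(C)/CCC#CCO[Si](C(C)(C)C)(c2ccccc2)c2ccccc2)O1 | intermediate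
17 | (4S,5R)-5-[(1E)-2-methyl-7-[(TBDPS)oxy]hept-1-en-5-yn-1-yl]-4-[(2S)-oxiran-2-yl]oxolan-2-one | O=C1C[C@H]([C@H]2CO2)[C@@H](/C=C(C)/CCC#CCO[Si](C(C)(C)C)(c2ccccc2)c2ccccc2)O1 | intermediate
18 | (6R,7R,8R)-8-hydroxy-14-[(TBDPS)oxy]germacra-1(10)Z,4E-dien-12,6-olide (C2 and C9 trans on the 1(10) olefin) | O[C@@H]1C/C(CO[Si](C(C)(C)C)(c2ccccc2)c2ccccc2)=C/CC/C(C)=C/[C@H]2OC(=O)C[C@@H]21 | intermediate
19 | (6R,7S,8R)-8-[(TES)oxy]-14-[(TBDPS)oxy]germacra-1(10)Z,4E-dien-12,6-olide | CC[Si](CC)(CC)O[C@@H]1C/C(CO[Si](C(C)(C)C)(c2ccccc2)c2ccccc2)=C/CC/C(C)=C/[C@H]2OC(=O)C[C@@H]21 | intermediate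
20 | (6R,7S,8R,11R)-13-(dimethylamino)-8-[(TES)oxy]-14-[(TBDPS)oxy]germacra-1(10)Z,4E-dien-12,6-olide (Mannich base, aminomethyl trans to C8) | CC[Si](CC)(CC)O[C@@H]1C/C(CO[Si](C(C)(C)C)(c2ccccc2)c2ccccc2)=C/CC/C(C)=C/[C@H]2OC(=O)[C@@H](CN(C)C)[C@@H]21 | intermediate
21 | (6R,7S,8R,11R)-13-(trimethylammonio)-8-[(TES)oxy]-14-[(TBDPS)oxy]germacra-1(10)Z,4E-dien-12,6-olide iodide (ammonium iodide) | CC[Si](CC)(CC)O[C@@H]1C/C(CO[Si](C(C)(C)C)(c2ccccc2)c2ccccc2)=C/CC/C(C)=C/[C@H]2OC(=O)[C@@H](C[N+](C)(C)C)[C@@H]21.[I-] | intermediate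
22 | (6R,7S,8R)-8-[(TES)oxy]-14-[(TBDPS)oxy]germacra-1(10)Z,4E,11(13)-trien-12,6-olide | CC[Si](CC)(CC)O[C@@H]1C/C(CO[Si](C(C)(C)C)(c2ccccc2)c2ccccc2)=C/CC/C(C)=C/[C@H]2OC(=O)C(=C)[C@@H]21 | intermediate
23 | (6R,7R,8R)-8-hydroxy-14-[(TBDPS)oxy]germacra-1(10)Z,4E,11(13)-trien-12,6-olide | O[C@@H]1C/C(CO[Si](C(C)(C)C)(c2ccccc2)c2ccccc2)=C/CC/C(C)=C/[C@H]2OC(=O)C(=C)[C@@H]21 | intermediate
24 | (6R,7R,8R)-8-(methacryloyloxy)-14-[(TBDPS)oxy]germacra-1(10)Z,4E,11(13)-trien-12,6-olide | C=C(C)C(=O)O[C@@H]1C/C(CO[Si](C(C)(C)C)(c2ccccc2)c2ccccc2)=C/CC/C(C)=C/[C@H]2OC(=O)C(=C)[C@@H]21 | intermediate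
25 | (6R,7R,8R)-14-hydroxy-8-(methacryloyloxy)germacra-1(10)Z,4E,11(13)-trien-12,6-olide | C=C(C)C(=O)O[C@@H]1C/C(CO)=C/CC/C(C)=C/[C@H]2OC(=O)C(=C)[C@@H]21 | intermediate
26 | (1R,6R,7R,8R,10S)-1,10-epoxy-14-hydroxy-8-(methacryloyloxy)germacra-4E,11(13)-dien-12,6-olide | C=C(C)C(=O)O[C@@H]1C[C@@]2(CO)O[C@@H]2CC/C(C)=C/[C@H]2OC(=O)C(=C)[C@@H]21 | intermediate
27 | (1R,6R,7R,8R,10S)-14-acetoxy-1,10-epoxy-8-(methacryloyloxy)germacra-4E,11(13)-dien-12,6-olide (CNP0150481.3) | C=C(C)C(=O)O[C@@H]1C[C@@]2(COC(C)=O)O[C@@H]2CC/C(C)=C/[C@H]2OC(=O)C(=C)[C@@H]21 | target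

**Step count**
Total: 18 steps. Longest linear sequence: 17 steps (steps 1–4 and 6–18, from hexa-1,5-diyne 1); step 5 is the only off-line step.

**Three steps most likely to fail**

Step 9 (CBS reduction of 15). The reagent must override the bias of the adjacent C7 stereocentre, and the bromoketone is base- and nucleophile-sensitive. Fallback (sets out from 15, comes back at 17): resolution instead of asymmetric reduction. Unselective Luche reduction (NaBH4, CeCl3, MeOH, −40 °C) gives 16 together with its C8-epimeric bromohydrin F1. K2CO3 in MeCN closes both, giving 17 and the C8-epimeric epoxide F2. Hydrolytic kinetic resolution with (salen)Co(OAc) (the enantiomer that consumes the (8R)-oxirane, fixed in a first run) and 0.55 equiv of water turns F2 into the polar diol F3, and unchanged 17 is separated by chromatography.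

Step 11 (new nickel-catalysed macrocyclisation of 17). Possible failures are exo closure, oligomerisation, or insertion of zerovalent nickel into the allylic lactone C6–O bond.

Step 13 (α-methylenation of 19). Quaternisation and elimination on the hindered macrocycle may stall or the liberated amine may add back. Fallback (sets out from 19, comes back at 22): carboxylation and decarboxylative methylenation. The lithium enolate (LiN(iPr)2, THF, −78 °C) is quenched with CO2 to give the α-carboxylic acid F4, which with aqueous formaldehyde and Et2NH in buffered AcOH undergoes Mannich condensation with loss of CO2 to give 22.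

**Further compounds**
F1 | step 9 | (4R,5R)-4-[(1R)-2-bromo-1-hydroxyethyl]-5-[(1E)-2-methyl-7-[(TBDPS)oxy]hept-1-en-5-yn-1-yl]oxolan-2-one | O=C1C[C@H]([C@@H](O)CBr)[C@@H](/C=C(C)/CCC#CCO[Si](C(C)(C)C)(c2ccccc2)c2ccccc2)O1
F2 | step 9 | (4S,5R)-5-[(1E)-2-methyl-7-[(TBDPS)oxy]hept-1-en-5-yn-1-yl]-4-[(2R)-oxiran-2-yl]oxolan-2-one | O=C1C[C@H]([C@@H]2CO2)[C@@H](/C=C(C)/CCC#CCO[Si](C(C)(C)C)(c2ccccc2)c2ccccc2)O1
F3 | step 9 | (4R,5R)-4-[(1R)-1,2-dihydroxyethyl]-5-[(1E)-2-methyl-7-[(TBDPS)oxy]hept-1-en-5-yn-1-yl]oxolan-2-one | O=C1C[C@H]([C@@H](O)CO)[C@@H](/C=C(C)/CCC#CCO[Si](C(C)(C)C)(c2ccccc2)c2ccccc2)O1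
F4 | step 13 | (6R,7S,8R,11R)-8-[(TES)oxy]-14-[(TBDPS)oxy]germacra-1(10)Z,4E-dien-12,6-olid-13-oic acid | CC[Si](CC)(CC)O[C@@H]1C/C(CO[Si](C(C)(C)C)(c2ccccc2)c2ccccc2)=C/CC/C(C)=C/[C@H]2OC(=O)[C@@H](C(=O)O)[C@@H]21
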